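At the time of reading, 4.0 min after the start, we want to know where free substrate stands, and the quantity that tells us is how fast it falls when each turnover also binds one more.

substrate 10 mM; acid 1.00 mM; time 4.0 min

    substrate + acid → weak acid + acid + target (k1 = 6.5 L mol⁻¹ s⁻¹)
    weak acid ⇌ conjugate base + acid, settled at all times (K2 = 6.3 × 10⁻⁹ M)
    substrate → weak acid + target (k3 = 0.0017 s⁻¹)
    weak acid → by-product carried off (k4 = 0.0060 s⁻¹)
    substrate + weak acid ⇌ idle adduct, settled at all times (K5 = 23000 L mol⁻¹)
    crystals ⇌ weak acid, rate k6*(cs6 - [weak acid]) while solid is left; crystals form when [weak acid] > cs6 (cs6 = 0.25 mM, k6 = 0.12 s⁻¹)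

- part of the substrate that has reacted at 4.0 min
- pH of the solution at 4.0 min

The two balances are the fastest rung. The ratio of conjugate base to weak acid is 6.30 × 10⁻⁶, with K2 far below c(acid), so c(acid) stays at its charge and the pH stays that of the charge. K5 times c(substrate) at the start is 230, so at the start nearly all of fresh weak acid goes at once into idle adduct, which holds a further substrate.

On the next rung, steps 1 and 3 form a pseudo-first-order loss with constant 0.00820 s⁻¹, and a first round leaves 14.0% of the charge. Putting the adduct back in, we go round again with the two-for-one constant, the rate at which free substrate falls when each turnover takes a second one with it, 0.0164 s⁻¹, which would leave 1.95%.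

But free weak acid climbs as substrate falls, and it meets the solubility 0.25 mM when c(substrate) is 0.800 mM. By our reckoning the two-for-one constant brings the flask there at 2.57 min, earlier than the reading. The time constant of the crystals, 8.33 s, is shorter than the 61.0 s of the two-for-one constant, so we expect free weak acid to stay somewhat above the solubility from then on. We commit to the conversion at that crossing, 92.0%, a figure that counts no loss of substrate after the crossing.

The forecast gives 94.1% and pH 3, holding that “Each weak acid formed immediately binds another substrate as adduct”; its conversion stands above ours.

The flask gives 94.0% and pH 3.00, with crystals at 0 mM after 2.00 min and 0.375 mM after 4.00 min. For the neighbour flask charged with 0.40 mM of acid, the two-for-one constant becomes 0.00860 s⁻¹, which leaves 12.7% of the substrate at the reading and puts the crossing at 4.89 min, after the reading. That neighbour flask shows crystals at 0 mM and substrate at 13.8%.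

(All constants belong to no real substance; the run is a simulation.)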